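## Retrosynthetic overview

- The strategy rests on one feature: rings A and B are both hexasubstituted benzenes with the same sequence of ring carbons (C–OMe, C–Me, C–OH, C–CH2, C–OH, C–acyl), and the single bridging CH2 sits between two C–OH carbons on each ring. Each ring therefore splits into a four-carbon unit (C–OMe, C–Me, one C–OH, the acyl-bearing CH) and a two-carbon unit (the bridge-bearing carbon and the other C–O carbon).
- The acyl groups go on last: isovaleryl on ring A by Friedel–Crafts acylation at its only ring CH, isobutyryl on ring B from an aryl bromide (lithiation, isobutyraldehyde, oxidation).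
- Ring A is disconnected to cyclobutenone 6 and a siloxyalkyne (24) that hangs on the bridging CH2 of ring B (Danheiser benzannulation).
- Ring B is disconnected the same way to cyclobutenone 6 and an allyl siloxyalkyne (10); the allyl arm is then turned into the propargyl arm and the second siloxyalkyne.
- Order of ring formation: the four-membered ring of 6, then ring B, then ring A.

Key step: step 11

Remark: the target is achiral; the alkene geometries written for the transient ketenes are the expected ones and have no consequence, since those carbons all end up aromatic.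

## Route

Step 1
Reactants: 1 chloroacetaldehyde dimethyl acetal
Product: 3 methoxyethyne, via sodium methoxyethynide 2 (not isolated)
Conditions: NaNH2 (3 equiv), liquid NH3, −33 °C; then cold brine (H2O), −70 °C; distil
Reagents that add atoms: none
Why: Twofold base-induced elimination (loss of methanol and of HCl) with NaNH2 stops at the acetylide salt 2, which water protonates to the ynol ether, as in the standard preparation of alkoxyethynes from chloroacetaldehyde acetals.

Step 2
Reactants: 3 methoxyethyne; 4 propionyl chloride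
Product: 6 (±)-3-methoxy-4-methylcyclobut-2-en-1-one, via methylketene 5 (not isolated)
Conditions: Et3N, Et2O, 0 °C to rt, slow addition of 4, excess 3
Reagents that add atoms: none
Why: Dehydrochlorination of 4 gives methylketene 5, whose carbonyl carbon is attacked by the nucleophilic CH terminus of the ynol ether in a regioselective ketene–alkyne [2+2] cycloaddition, so the methyl-bearing carbon lies next to C–OMe; the one stereocentre (C4) forms as a racemate and is erased on aromatisation.

Step 3
Reactants: 7 pent-1-en-4-yne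
Product: 10 triisopropyl(pent-4-en-1-yn-1-yloxy)silane, via lithium pent-4-en-1-yn-1-ide 8 (not isolated), via lithium pent-4-en-1-yn-1-olate 9 (not isolated)
Conditions: n-BuLi, THF, −78 °C; LiOOt-Bu (from t-BuOOH and LiN(SiMe3)2), −78 to 0 °C; TIPSOTf, −78 to 0 °C
Reagents that add atoms: tert-butyl hydroperoxide CC(C)(C)OO; triisopropylsilyl trifluoromethanesulfonate CC(C)[Si](OS(=O)(=O)C(F)(F)F)(C(C)C)C(C)C
Why: Acetylide 8, formed irreversibly at low temperature so the skipped enyne does not isomerise, is oxidised at carbon by the electrophilic oxygen of LiOOt-Bu to ynolate 9 (Julia ynolate synthesis), and the bulky silyl triflate then reacts at oxygen to give the siloxyalkyne.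

Step 4
Reactants: 6 (±)-3-methoxy-4-methylcyclobut-2-en-1-one; 10 triisopropyl(pent-4-en-1-yn-1-yloxy)silane
Product: 15 2-allyl-5-methoxy-6-methyl-3-(triisopropylsilyloxy)phenol, via vinylketene 11 (not isolated), via vinylcyclobutenone 12 (not isolated), via dienylketene 13 (not isolated), via cyclohexadienone 14 (not isolated)
Conditions: toluene, 80 °C then 110 °C, sealed vessel
Reagents that add atoms: none
Why: Danheiser benzannulation, in which 4π opening of 6 to vinylketene 11, regioselective [2+2] with the siloxyalkyne to 12, 4π opening to 13, 6π electrocyclisation to 14 and tautomerisation should give ring B with the allyl group between the C–OH and C–OSi carbons and no stereocentre left.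

Step 5
Reactants: 15 2-allyl-5-methoxy-6-methyl-3-(triisopropylsilyloxy)phenol
Product: 16 2-allyl-5-methoxy-4-methylbenzene-1,3-diol
Conditions: Bu4NF, AcOH, THF, 0 °C
Reagents that add atoms: none
Why: Fluoride-mediated desilylation of the aryl silyl ether, with acetic acid buffering the electron-rich phenoxide against air oxidation.

Step 6
Reactants: 16 2-allyl-5-methoxy-4-methylbenzene-1,3-diol
Product: 17 2-allyl-5-methoxy-1,3-bis(methoxymethoxy)-4-methylbenzene
Conditions: NaH, MOMCl, DMF, 0 °C to rt
Reagents that add atoms: chloromethyl methyl ether COCCl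
Why: Williamson-type O-alkylation of both sodium phenoxides with the reactive alkoxymethyl chloride masks the hydroxyls as acetal ethers that tolerate the bases and organolithiums used later.

Step 7
Reactants: 17 2-allyl-5-methoxy-1,3-bis(methoxymethoxy)-4-methylbenzene
Product: 18 3-allyl-1-bromo-6-methoxy-2,4-bis(methoxymethoxy)-5-methylbenzene
Conditions: NBS, MeCN, 0 °C, dark
Reagents that add atoms: N-bromosuccinimide O=C1CCC(=O)N1Br
Why: Electrophilic aromatic bromination can occur only at the single ring CH, which is activated ortho and para by three oxygen substituents and so should react far faster than the monosubstituted alkene; bromination is placed after phenol protection to avoid bromoetherification of an ortho-allyl phenol.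

Step 8
Reactants: 18 3-allyl-1-bromo-6-methoxy-2,4-bis(methoxymethoxy)-5-methylbenzene
Product: 20 2-[3-bromo-4-methoxy-2,6-bis(methoxymethoxy)-5-methylphenyl]acetaldehyde, via diol 19 (not isolated)
Conditions: OsO4 (cat.), NaIO4, 2,6-lutidine, dioxane/H2O, rt
Reagents that add atoms: osmium tetroxide O=[Os](=O)(=O)=O; sodium periodate [Na+].[O-][I](=O)(=O)=O
Why: Lemieux–Johnson oxidation, in which catalytic dihydroxylation of the terminal alkene to diol 19 and in situ periodate glycol cleavage give the arylacetaldehyde, the lutidine buffer suppressing over-oxidation; the diol stereocentre is transient.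

Step 9
Reactants: 20 2-[3-bromo-4-methoxy-2,6-bis(methoxymethoxy)-5-methylphenyl]acetaldehyde
Product: 21 1-bromo-6-methoxy-2,4-bis(methoxymethoxy)-5-methyl-3-(prop-2-yn-1-yl)benzene
Conditions: dimethyl (1-diazo-2-oxopropyl)phosphonate, K2CO3, MeOH, 0 °C to rt, crude 20 used at once
Reagents that add atoms: dimethyl (1-diazo-2-oxopropyl)phosphonate CC(=O)C(=[N+]=[N-])P(=O)(OC)OC
Why: Seyferth–Gilbert homologation in its Ohira–Bestmann form, in which the diazomethylphosphonate anion made in situ olefinates the aldehyde and loss of nitrogen with 1,2-hydrogen shift gives the terminal alkyne under conditions that spare the aryl bromide and the acetals.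

Step 10
Reactants: 21 1-bromo-6-methoxy-2,4-bis(methoxymethoxy)-5-methyl-3-(prop-2-yn-1-yl)benzene
Product: 24 {3-[3-bromo-4-methoxy-2,6-bis(methoxymethoxy)-5-methylphenyl]prop-1-yn-1-yloxy}triisopropylsilane, via lithium alkynide 22 (not isolated), via lithium ynolate 23 (not isolated)
Conditions: LiN(SiMe3)2, THF, −78 °C; LiOOt-Bu (from t-BuOOH and LiN(SiMe3)2), −78 to 0 °C; TIPSOTf, −78 to 0 °C
Reagents that add atoms: tert-butyl hydroperoxide CC(C)(C)OO; triisopropylsilyl trifluoromethanesulfonate CC(C)[Si](OS(=O)(=O)C(F)(F)F)(C(C)C)C(C)C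
Why: The amide base deprotonates the terminal alkyne without halogen–metal exchange at the aryl bromide, and alkynide 22 is oxidised by LiOOt-Bu to ynolate 23, which the bulky silyl triflate traps on oxygen (Julia ynolate synthesis).

Step 11
Reactants: 6 (±)-3-methoxy-4-methylcyclobut-2-en-1-one; 24 {3-[3-bromo-4-methoxy-2,6-bis(methoxymethoxy)-5-methylphenyl]prop-1-yn-1-yloxy}triisopropylsilane
Product: 28 2-{[3-bromo-4-methoxy-2,6-bis(methoxymethoxy)-5-methylphenyl]methyl}-5-methoxy-6-methyl-3-(triisopropylsilyloxy)phenol, via vinylcyclobutenone 25 (not isolated), via dienylketene 26 (not isolated), via cyclohexadienone 27 (not isolated)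
Conditions: 6 (excess), toluene, 80 °C then 110 °C, sealed vessel
Reagents that add atoms: none
Why: On heating, 6 reopens by the same 4π electrocyclic cleavage as in step 4 to the vinylketene already numbered 11, whose ketene C=O carbon is attacked by the nucleophilic benzyl-bearing carbon of ynol ether 24 while the silyloxy-bearing carbon bonds to the ketene α-carbon, giving 4-vinylcyclobutenone 25 by ketene–alkyne [2+2] cycloaddition. Reversible 4π opening of 25 gives dienylketene 26, and ring A is closed by a six-electron disrotatory electrocyclisation that joins the ketene carbon to the methyl-bearing diene terminus, the resulting cyclohexa-2,4-dienone 27 tautomerising through its single ring hydrogen to phenol 28. The closest known chemistry is the Danheiser benzannulation of cyclobutenones with trialkylsilyloxyalkynes, together with the thermal opening of other 3-oxygenated cyclobutenones to vinylketenes. No stereocentre survives, since C4 of racemic 6 and the sp3 carbons of 25 and 27 all become aromatic carbons. The selectivity needed is the regiochemistry of the [2+2] step, which the polarisation of the siloxyalkyne secures (its oxygen-free carbon is the nucleophile), so the bridging CH2 ends up between the C–OH and C–OSi carbons and the one ring CH lies between C–OMe and C–OSi. Because the cascade is thermal and neutral, the aryl bromide, the MOM acetals and the diarylmethane CH2 should not be touched.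

Step 12
Reactants: 28 2-{[3-bromo-4-methoxy-2,6-bis(methoxymethoxy)-5-methylphenyl]methyl}-5-methoxy-6-methyl-3-(triisopropylsilyloxy)phenol
Product: 29 [2-{[3-bromo-4-methoxy-2,6-bis(methoxymethoxy)-5-methylphenyl]methyl}-5-methoxy-3-(methoxymethoxy)-4-methylphenoxy]triisopropylsilane
Conditions: NaH, MOMCl, THF/DMF, 0 °C to rt
Reagents that add atoms: chloromethyl methyl ether COCCl
Why: Irreversible deprotonation of the hindered phenol and O-alkylation with MOMCl removes the last acidic OH before the organolithium step, and the aryl silyl ether, being meta to the phenoxide, cannot migrate.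

Step 13
Reactants: 29 [2-{[3-bromo-4-methoxy-2,6-bis(methoxymethoxy)-5-methylphenyl]methyl}-5-methoxy-3-(methoxymethoxy)-4-methylphenoxy]triisopropylsilane; 30 isobutyraldehyde
Product: 32 1-[3-{[4-methoxy-2-(methoxymethoxy)-3-methyl-6-(triisopropylsilyloxy)phenyl]methyl}-6-methoxy-2,4-bis(methoxymethoxy)-5-methylphenyl]-2-methylpropan-1-ol, via aryllithium 31 (not isolated)
Conditions: n-BuLi, THF, −78 °C; then 30, −78 °C; H2O
Reagents that add atoms: none
Why: Bromine–lithium exchange outruns any deprotonation at −78 °C and gives aryllithium 31, stabilised by the flanking OMe and OMOM groups, which undergoes 1,2-addition to the aldehyde; the new carbinol centre forms as a racemate and is removed by the next oxidation.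

Step 14
Reactants: 32 1-[3-{[4-methoxy-2-(methoxymethoxy)-3-methyl-6-(triisopropylsilyloxy)phenyl]methyl}-6-methoxy-2,4-bis(methoxymethoxy)-5-methylphenyl]-2-methylpropan-1-ol
Product: 33 1-[3-{[4-methoxy-2-(methoxymethoxy)-3-methyl-6-(triisopropylsilyloxy)phenyl]methyl}-6-methoxy-2,4-bis(methoxymethoxy)-5-methylphenyl]-2-methylpropan-1-one
Conditions: Dess–Martin periodinane, CH2Cl2, 0 °C to rt
Reagents that add atoms: none
Why: Dess–Martin oxidation converts the hindered benzylic alcohol into the aryl ketone under near-neutral conditions that spare the acetals and the silyl ether.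

Step 15
Reactants: 33 1-[3-{[4-methoxy-2-(methoxymethoxy)-3-methyl-6-(triisopropylsilyloxy)phenyl]methyl}-6-methoxy-2,4-bis(methoxymethoxy)-5-methylphenyl]-2-methylpropan-1-one
Product: 34 1-[3-{[6-hydroxy-4-methoxy-2-(methoxymethoxy)-3-methylphenyl]methyl}-6-methoxy-2,4-bis(methoxymethoxy)-5-methylphenyl]-2-methylpropan-1-one
Conditions: Bu4NF, AcOH, THF, 0 °C to rt
Reagents that add atoms: none
Why: Fluoride-mediated desilylation frees the one silylated phenol while the other three hydroxyls stay protected, so only a single, buffered phenol is exposed.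

Step 16
Reactants: 34 1-[3-{[6-hydroxy-4-methoxy-2-(methoxymethoxy)-3-methylphenyl]methyl}-6-methoxy-2,4-bis(methoxymethoxy)-5-methylphenyl]-2-methylpropan-1-one
Product: 35 1-{3-[(2,6-dihydroxy-4-methoxy-3-methylphenyl)methyl]-2,4-dihydroxy-6-methoxy-5-methylphenyl}-2-methylpropan-1-one
Conditions: conc. HCl (cat.), MeOH, rt to 40 °C, under argon
Reagents that add atoms: none
Why: Acid-catalysed acetal exchange with methanol removes the three MOM groups as dimethoxymethane, the acid being kept dilute and the temperature low out of respect for the diarylmethane.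

Step 17
Reactants: 35 1-{3-[(2,6-dihydroxy-4-methoxy-3-methylphenyl)methyl]-2,4-dihydroxy-6-methoxy-5-methylphenyl}-2-methylpropan-1-one; 36 isovaleryl chloride
Product: 37 1-[3-{[2,6-dihydroxy-4-methoxy-3-methyl-5-(2-methylpropanoyl)phenyl]methyl}-2,4-dihydroxy-6-methoxy-5-methylphenyl]-3-methylbutan-1-one (target)
Conditions: AlCl3, CH2Cl2/MeNO2, 0 °C to rt; then cold 1 M HCl
Reagents that add atoms: none
Why: Friedel–Crafts acylation of the very electron-rich ring A at its only unsubstituted carbon, ortho to a hydroxyl and a methoxyl, while ring B has no free position, any O-acyl product being carried on to the C-acyl ketone by Fries-type transfer under the same Lewis acid.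

## Compound list

1 | chloroacetaldehyde dimethyl acetal | COC(CCl)OC | starting material
2 | sodium methoxyethynide | COC#[C-].[Na+] | intermediate (not isolated)
3 | methoxyethyne | COC#C | intermediate
4 | propionyl chloride | CCC(=O)Cl | starting material
5 | methylketene | CC=C=O | intermediate (not isolated)
6 | (±)-3-methoxy-4-methylcyclobut-2-en-1-one | COC1=CC(=O)C1C | intermediate
7 | pent-1-en-4-yne | C=CCC#C | starting material
8 | lithium pent-4-en-1-yn-1-ide | C=CCC#[C-].[Li+] | intermediate (not isolated)
9 | lithium pent-4-en-1-yn-1-olate | C=CCC#C[O-].[Li+] | intermediate (not isolated)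
10 | triisopropyl(pent-4-en-1-yn-1-yloxy)silane | C=CCC#CO[Si](C(C)C)(C(C)C)C(C)C | intermediate
11 | (3Z)-3-methoxypenta-1,3-dien-1-one (vinylketene) | O=C=C/C(OC)=C/C | intermediate (not isolated)
12 | (±)-2-allyl-4-[(1Z)-1-methoxyprop-1-en-1-yl]-3-(triisopropylsilyloxy)cyclobut-2-en-1-one | C=CCC1=C(O[Si](C(C)C)(C(C)C)C(C)C)C(/C(OC)=C/C)C1=O | intermediate (not isolated)
13 | (3E,5Z)-2-allyl-5-methoxy-3-(triisopropylsilyloxy)hepta-1,3,5-trien-1-one (dienylketene) | O=C=C(CC=C)/C(O[Si](C(C)C)(C(C)C)C(C)C)=C\C(OC)=C\C | intermediate (not isolated)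
14 | (±)-2-allyl-5-methoxy-6-methyl-3-(triisopropylsilyloxy)cyclohexa-2,4-dien-1-one | O=C1C(CC=C)=C(O[Si](C(C)C)(C(C)C)C(C)C)C=C(OC)C1C | intermediate (not isolated)
15 | 2-allyl-5-methoxy-6-methyl-3-(triisopropylsilyloxy)phenol | COc1cc(O[Si](C(C)C)(C(C)C)C(C)C)c(CC=C)c(O)c1C | intermediate
16 | 2-allyl-5-methoxy-4-methylbenzene-1,3-diol | COc1cc(O)c(CC=C)c(O)c1C | intermediate
17 | 2-allyl-5-methoxy-1,3-bis(methoxymethoxy)-4-methylbenzene | COc1cc(OCOC)c(CC=C)c(OCOC)c1C | intermediate
18 | 3-allyl-1-bromo-6-methoxy-2,4-bis(methoxymethoxy)-5-methylbenzene | COc1c(Br)c(OCOC)c(CC=C)c(OCOC)c1C | intermediate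
19 | (±)-3-[3-bromo-4-methoxy-2,6-bis(methoxymethoxy)-5-methylphenyl]propane-1,2-diol | COc1c(Br)c(OCOC)c(CC(O)CO)c(OCOC)c1C | intermediate (not isolated)
20 | 2-[3-bromo-4-methoxy-2,6-bis(methoxymethoxy)-5-methylphenyl]acetaldehyde | COc1c(Br)c(OCOC)c(CC=O)c(OCOC)c1C | intermediate
21 | 1-bromo-6-methoxy-2,4-bis(methoxymethoxy)-5-methyl-3-(prop-2-yn-1-yl)benzene | COc1c(Br)c(OCOC)c(CC#C)c(OCOC)c1C | intermediate
22 | lithium 3-[3-bromo-4-methoxy-2,6-bis(methoxymethoxy)-5-methylphenyl]prop-1-yn-1-ide | COc1c(Br)c(OCOC)c(CC#[C-])c(OCOC)c1C.[Li+] | intermediate (not isolated)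
23 | lithium 3-[3-bromo-4-methoxy-2,6-bis(methoxymethoxy)-5-methylphenyl]prop-1-yn-1-olate | COc1c(Br)c(OCOC)c(CC#C[O-])c(OCOC)c1C.[Li+] | intermediate (not isolated)
24 | {3-[3-bromo-4-methoxy-2,6-bis(methoxymethoxy)-5-methylphenyl]prop-1-yn-1-yloxy}triisopropylsilane | COc1c(Br)c(OCOC)c(CC#CO[Si](C(C)C)(C(C)C)C(C)C)c(OCOC)c1C | intermediate
25 | (±)-2-{[3-bromo-4-methoxy-2,6-bis(methoxymethoxy)-5-methylphenyl]methyl}-4-[(1Z)-1-methoxyprop-1-en-1-yl]-3-(triisopropylsilyloxy)cyclobut-2-en-1-one | COc1c(Br)c(OCOC)c(CC2=C(O[Si](C(C)C)(C(C)C)C(C)C)C(/C(OC)=C/C)C2=O)c(OCOC)c1C | intermediate (not isolated)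
26 | (3E,5Z)-2-{[3-bromo-4-methoxy-2,6-bis(methoxymethoxy)-5-methylphenyl]methyl}-5-methoxy-3-(triisopropylsilyloxy)hepta-1,3,5-trien-1-one | COc1c(Br)c(OCOC)c(CC(=C=O)/C(O[Si](C(C)C)(C(C)C)C(C)C)=C\C(OC)=C\C)c(OCOC)c1C | intermediate (not isolated)
27 | (±)-2-{[3-bromo-4-methoxy-2,6-bis(methoxymethoxy)-5-methylphenyl]methyl}-5-methoxy-6-methyl-3-(triisopropylsilyloxy)cyclohexa-2,4-dien-1-one | COc1c(Br)c(OCOC)c(CC2=C(O[Si](C(C)C)(C(C)C)C(C)C)C=C(OC)C(C)C2=O)c(OCOC)c1C | intermediate (not isolated)
28 | 2-{[3-bromo-4-methoxy-2,6-bis(methoxymethoxy)-5-methylphenyl]methyl}-5-methoxy-6-methyl-3-(triisopropylsilyloxy)phenol | COc1cc(O[Si](C(C)C)(C(C)C)C(C)C)c(Cc2c(OCOC)c(C)c(OC)c(Br)c2OCOC)c(O)c1C | intermediate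
29 | [2-{[3-bromo-4-methoxy-2,6-bis(methoxymethoxy)-5-methylphenyl]methyl}-5-methoxy-3-(methoxymethoxy)-4-methylphenoxy]triisopropylsilane | COc1cc(O[Si](C(C)C)(C(C)C)C(C)C)c(Cc2c(OCOC)c(C)c(OC)c(Br)c2OCOC)c(OCOC)c1C | intermediate
30 | isobutyraldehyde | CC(C)C=O | starting material
31 | aryllithium from 29 (lithium in place of bromine on ring B) | COc1cc(O[Si](C(C)C)(C(C)C)C(C)C)c(Cc2c(OCOC)c(C)c(OC)c([Li])c2OCOC)c(OCOC)c1C | intermediate (not isolated)
32 | (±)-1-[3-{[4-methoxy-2-(methoxymethoxy)-3-methyl-6-(triisopropylsilyloxy)phenyl]methyl}-6-methoxy-2,4-bis(methoxymethoxy)-5-methylphenyl]-2-methylpropan-1-ol | COc1cc(O[Si](C(C)C)(C(C)C)C(C)C)c(Cc2c(OCOC)c(C)c(OC)c(C(O)C(C)C)c2OCOC)c(OCOC)c1C | intermediate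
33 | 1-[3-{[4-methoxy-2-(methoxymethoxy)-3-methyl-6-(triisopropylsilyloxy)phenyl]methyl}-6-methoxy-2,4-bis(methoxymethoxy)-5-methylphenyl]-2-methylpropan-1-one | COc1cc(O[Si](C(C)C)(C(C)C)C(C)C)c(Cc2c(OCOC)c(C)c(OC)c(C(=O)C(C)C)c2OCOC)c(OCOC)c1C | intermediate
34 | 1-[3-{[6-hydroxy-4-methoxy-2-(methoxymethoxy)-3-methylphenyl]methyl}-6-methoxy-2,4-bis(methoxymethoxy)-5-methylphenyl]-2-methylpropan-1-one | COc1cc(O)c(Cc2c(OCOC)c(C)c(OC)c(C(=O)C(C)C)c2OCOC)c(OCOC)c1C | intermediate
35 | 1-{3-[(2,6-dihydroxy-4-methoxy-3-methylphenyl)methyl]-2,4-dihydroxy-6-methoxy-5-methylphenyl}-2-methylpropan-1-one | COc1cc(O)c(Cc2c(O)c(C)c(OC)c(C(=O)C(C)C)c2O)c(O)c1C | intermediate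
36 | isovaleryl chloride | CC(C)CC(=O)Cl | starting material
37 | 1-[3-{[2,6-dihydroxy-4-methoxy-3-methyl-5-(2-methylpropanoyl)phenyl]methyl}-2,4-dihydroxy-6-methoxy-5-methylphenyl]-3-methylbutan-1-one (CNP0265841.0) | COc1c(C)c(O)c(Cc2c(O)c(C)c(OC)c(C(=O)C(C)C)c2O)c(O)c1C(=O)CC(C)C | target

## Step count

Total: 17 steps. Longest linear sequence: 16 steps (steps 1, 2 and 4 to 17); step 3 is a side branch, and cyclobutenone 6 is used in both step 4 and step 11.

## Steps most likely to fail

**Step 17 (Friedel–Crafts acylation of the free tetraphenol).** The Lewis acid may protonate or complex ring A at the bridge carbon and cleave or scramble the diarylmethane by retro-Friedel–Crafts alkylation. Acylation may also stop at oxygen, or the methyl ether next to a chelated carbonyl may be cleaved. The fallback introduces the isovaleryl group by the same organolithium logic used for ring B, before any phenol is freed. It sets out from carbinol 32. NBS in MeCN at 0 °C should brominate the single ring A CH to give the ring A bromide F1. Treatment with n-BuLi in THF at −78 °C (one equivalent for the hydroxyl, one for bromine–lithium exchange), kept cold so that the neighbouring silyl group does not migrate from oxygen to the lithiated carbon, followed by 3-methylbutanal, should give the bis-carbinol F2. Dess–Martin periodinane should oxidise both carbinols to the protected diketone F3. Bu4NF/AcOH should then give the mono-phenol diketone F4, and catalytic HCl in MeOH should remove the three MOM groups, so the fallback comes back to the route at target 37.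

**Step 11 (second benzannulation, key step).** The donor-substituted cyclobutenone may open only at temperatures at which the hindered siloxyalkyne isomerises to a silylketene. Alternatively the vinylketene may be consumed by oligomerisation or by acylating the product phenol before it meets the alkyne. The fallback generates the same vinylketene 11 at or below room temperature by 1,4-dehydrochlorination of an acid chloride instead of by electrocyclic opening. Commercial methyl 3-oxopentanoate with HC(OMe)3 and catalytic H2SO4 in MeOH should give methyl (E)-3-methoxypent-2-enoate F5. LiOH in aqueous THF should give (E)-3-methoxypent-2-enoic acid F6, and oxalyl chloride with catalytic DMF should give (E)-3-methoxypent-2-enoyl chloride F7. The fallback then sets out from siloxyalkyne 24: slow addition of the acid chloride to 24 and Et3N in CH2Cl2 at 0 °C to rt should give vinylcyclobutenone 25 by ketene–siloxyalkyne [2+2] cycloaddition. Gentle warming in toluene (60 to 80 °C) should carry 25 through 26 and 27, and the fallback comes back to the route at phenol 28. The same device would serve step 4 with siloxyalkyne 10.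

**Step 9 (Ohira–Bestmann homologation).** The arylacetaldehyde may enolise and self-condense in basic methanol, and the propargyl arene may isomerise to the aryl allene under the same conditions. The fallback makes the alkyne by aprotic Corey–Fuchs chemistry before the bromine is on the ring, so that n-BuLi can be used. It sets out from the bis-MOM allyl arene 17. OsO4/NaIO4/2,6-lutidine should give 2-[4-methoxy-2,6-bis(methoxymethoxy)-3-methylphenyl]acetaldehyde F8. CBr4/PPh3 in CH2Cl2 at 0 °C should give 2-(3,3-dibromoprop-2-en-1-yl)-5-methoxy-1,3-bis(methoxymethoxy)-4-methylbenzene F9. Two equivalents of n-BuLi in THF at −78 °C, then water, should give 5-methoxy-1,3-bis(methoxymethoxy)-4-methyl-2-(prop-2-yn-1-yl)benzene F10, the alkyne being held as its lithium acetylide until the quench. NBS in MeCN at 0 °C should then brominate the lone ring CH, and the fallback comes back to the route at propargyl arene 21.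

## Further compounds

F1 | step 17 | (±)-1-[3-{[3-bromo-4-methoxy-6-(methoxymethoxy)-5-methyl-2-(triisopropylsilyloxy)phenyl]methyl}-6-methoxy-2,4-bis(methoxymethoxy)-5-methylphenyl]-2-methylpropan-1-ol | COc1c(Br)c(O[Si](C(C)C)(C(C)C)C(C)C)c(Cc2c(OCOC)c(C)c(OC)c(C(O)C(C)C)c2OCOC)c(OCOC)c1C
F2 | step 17 | 1-[3-{[3-(1-hydroxy-3-methylbutyl)-4-methoxy-6-(methoxymethoxy)-5-methyl-2-(triisopropylsilyloxy)phenyl]methyl}-6-methoxy-2,4-bis(methoxymethoxy)-5-methylphenyl]-2-methylpropan-1-ol (mixture of diastereomers) | COc1c(C(O)CC(C)C)c(O[Si](C(C)C)(C(C)C)C(C)C)c(Cc2c(OCOC)c(C)c(OC)c(C(O)C(C)C)c2OCOC)c(OCOC)c1C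
F3 | step 17 | 1-[3-{[4-methoxy-6-(methoxymethoxy)-5-methyl-3-(3-methylbutanoyl)-2-(triisopropylsilyloxy)phenyl]methyl}-6-methoxy-2,4-bis(methoxymethoxy)-5-methylphenyl]-2-methylpropan-1-one | COc1c(C(=O)CC(C)C)c(O[Si](C(C)C)(C(C)C)C(C)C)c(Cc2c(OCOC)c(C)c(OC)c(C(=O)C(C)C)c2OCOC)c(OCOC)c1C
F4 | step 17 | 1-[3-{[2-hydroxy-4-methoxy-6-(methoxymethoxy)-5-methyl-3-(3-methylbutanoyl)phenyl]methyl}-6-methoxy-2,4-bis(methoxymethoxy)-5-methylphenyl]-2-methylpropan-1-one | COc1c(C(=O)CC(C)C)c(O)c(Cc2c(OCOC)c(C)c(OC)c(C(=O)C(C)C)c2OCOC)c(OCOC)c1C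
F5 | step 11 | methyl (E)-3-methoxypent-2-enoate | CC/C(OC)=C\C(=O)OC
F6 | step 11 | (E)-3-methoxypent-2-enoic acid | CC/C(OC)=C\C(=O)O
F7 | step 11 | (E)-3-methoxypent-2-enoyl chloride | CC/C(OC)=C\C(=O)Cl
F8 | step 9 | 2-[4-methoxy-2,6-bis(methoxymethoxy)-3-methylphenyl]acetaldehyde | COc1cc(OCOC)c(CC=O)c(OCOC)c1C
F9 | step 9 | 2-(3,3-dibromoprop-2-en-1-yl)-5-methoxy-1,3-bis(methoxymethoxy)-4-methylbenzene | COc1cc(OCOC)c(CC=C(Br)Br)c(OCOC)c1C
F10 | step 9 | 5-methoxy-1,3-bis(methoxymethoxy)-4-methyl-2-(prop-2-yn-1-yl)benzene | COc1cc(OCOC)c(CC#C)c(OCOC)c1C
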